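Read at 40 h, 52 h or 68 h, a flask charged with 0.10 M of substrate has its charge spread over a few products, and we must say which holds most and how much.

| setting | alpha | theta | Monday's | Saturday's | Friday's |
|---|---|---|---|---|---|
| substrate | 0.067 M | 0.15 M | 0.10 M | 0.10 M | 0.10 M |
| gas | 11 mM (held) | 11 mM (held) | 11 mM (held) | 11 mM (held) | 11 mM (held) |
| remark | run made earlier | run made earlier |  |  |  |
| time |  |  | 40 h | 52 h | 68 h |

| run | time / h | isomer of the product / % | substrate / % | intermediate / % | target / % | over-reaction product / % |
|---|---|---|---|---|---|---|
| alpha | 6.00 | 12.5 | 51.4 | 17.2 | 16.7 | 2.0 |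
| alpha | 12.0 | 32.9 | 18.0 | 16.8 | 23.5 | 8.7 |
| alpha | 20.0 | 52.0 | 2.2 | 10.3 | 14.7 | 20.3 |
| alpha | 25.0 | 58.4 | 0.3 | 6.3 | 9.7 | 25.5 |
| alpha | 30.0 | 60.3 | 0 | 4.3 | 5.9 | 29.4 |
| alpha | 40.0 | 62.0 | 0 | 1.8 | 2.8 | 33.7 |
| theta | 2.50 | 1.7 | 88.0 | 7.3 | 3.4 | 0.1 |
| theta | 8.00 | 11.6 | 61.5 | 12.5 | 13.8 | 0.8 |
| theta | 15.0 | 29.2 | 32.5 | 15.0 | 18.5 | 4.0 |
| theta | 20.0 | 41.8 | 16.6 | 14.4 | 19.8 | 7.8 |
| theta | 30.0 | 59.4 | 2.7 | 8.5 | 12.0 | 17.4 |
| theta | 40.0 | 66.1 | 0.1 | 3.8 | 4.6 | 24.6 |

(scatter of a reading: 0.3 percentage points)

* which of these there is most of at the end, counted by the substrate in it, Monday's (over-reaction product / intermediate / target / isomer of the product)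
* which of these there is most of at the end, counted by the substrate in it, Saturday's (over-reaction product / intermediate / target / isomer of the product)
* which of these there is most of at the end, counted by the substrate in it, Friday's (over-reaction product / intermediate / target / isomer of the product)
* the largest of these amounts at the end, in percent of the substrate charged, Monday's
* the largest of these amounts at the end, in percent of the substrate charged, Saturday's
* the largest of these amounts at the end, in percent of the substrate charged, Friday's

- at the start none of the gas is in solution

1. We keep the books in shares of the charge. Substrate, the limiting reagent, stands at 0% at the alpha run's last reading, 40.0 h.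
2. The entries there are isomer 62.0%, over-reaction product 33.7%, target 2.8% and intermediate 1.8%. They close at 100%, and isomer is the largest entry.
3. From 30.0 h to 40.0 h in the alpha run, over-reaction product gained 4.3 percentage points while target averaged 4.35%. With the gas held, this reads as a pseudo-first-order bite on target of 0.0989 h⁻¹.
4. If target is fed from isomer, isomer drains at the bite times the ratio of target to isomer, here 0.0452, which gives 0.00446 h⁻¹.
5. In powers of ten, the tenfold time, the hours in which that drain would cut isomer by a factor of ten, is 516 h.
6. Our reckoning: we take the sum of isomer and over-reaction product as constant, so the two meet at their mean, 47.9%. At this drain isomer gets there 58.1 h after the alpha run's last reading, at 98.0 h, later than 68 h, so we expect isomer to lead in each flask. We put Monday's isomer between 62.0% and 66.1%, the two runs' readings at 40.0 h. At this drain it should then fall towards Friday's, to about 0.883 of its share on Monday's.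
7. The forecast names isomer of the product each time, since “it looks like a stable end product”, and gives 63.9%, 65% and 65.4%, rising. There we part.
8. The flasks give isomer of the product each time, with 64.4%, 63.9% and 61.8%, falling. The forecast's widest gap, on Friday's, is 3.6 points.

    substrate + partner → intermediate + by-product (k = 32.0 M⁻¹ h⁻¹)
    intermediate ⇌ target (K = 1.50, k = 0.520 h⁻¹)
    intermediate ⇌ isomer of the product (K = 31.0, k = 0.190 h⁻¹)
    partner + target → over-reaction product (k = 9.60 M⁻¹ h⁻¹)
    gas ⇌ partner, rate k5*(csat - [partner]) (kL = 0.850 h⁻¹)

In Monday's flask, intermediate and isomer, by their step alone, relax against each other with a half-life of 3.53 h, short against 40 h, and intermediate and target, by theirs alone, relax faster, at 0.800 h. Friday's end shares give a tenfold time of 974 h, and Friday's isomer, falling to 14.9% by 680 h, shows 991 h. Saturday's end shares give 808 h, and Saturday's isomer, falling to 21.6% by 520 h, shows 994 h.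

Readings and results stem from a simulated flask for substances that don't exist; the scatter is artificial.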